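The earlier runs and the new flask were computed for an exercise; noise was put on by code.

Of the 3 questions on this flask, two ask for one excess at different times, and one ratio answers both. A single-handed free catalyst turns a racemate of the two substrates into two products.

in all of them: left-handed substrate 0.050 M; right-handed substrate 0.050 M

|  | partner | precatalyst | impurity | remark | time |
|---|---|---|---|---|---|
| winter | 0.20 M | 1 mM | 0.10 mM | run made earlier |  |
| dusk | 0.20 M | 1 mM | 0.22 mM | run made earlier |  |
| dawn | 0.20 M | 2 mM | 0.15 mM | run made earlier |  |
| flask | 0.200 M | 1.0 mM | 0.15 mM |  | 10 h |

| run | time / h | left-handed product / % | right-handed product / % |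
|---|---|---|---|
| winter | 0.667 | 12.6 | 1.8 |
| winter | 1.33 | 27.2 | 3.4 |
| winter | 3.00 | 41.6 | 6.5 |
| winter | 8.00 | 56.5 | 8.3 |
| dusk | 2.00 | 30.7 | 6.1 |
| dusk | 4.00 | 39.2 | 5.3 |
| dusk | 6.00 | 50.0 | 5.9 |
| dusk | 8.00 | 52.2 | 8.2 |
| dawn | 1.00 | 33.8 | 6.3 |
| dawn | 3.00 | 60.3 | 9.8 |
| dawn | 5.00 | 67.5 | 11.4 |
| dawn | 8.00 | 72.1 | 11.0 |

(standard deviation of a reading: 1 percentage point)

- free catalyst is single-handed; left-handed substrate and right-handed substrate are mirror images of each other, charged as a racemate, each of them at the stated concentration
- what was read earlier has a scatter of 1 percentage point, one standard deviation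
- an excess is the difference of the two amounts in percent of their sum
- an excess is below zero if the other one leads

* excess of left-handed product over right-handed product in the product at 12 min
* excess of left-handed product over right-handed product in the product at 10 h
* part of the left-handed substrate and right-handed substrate charged together that has reacted at 10 h

The dawn run holds 72.1 % of left-handed product at 8.00 h, more than the 50.0 % of the charge that began as left-handed substrate, so right-handed substrate must be turning into left-handed substrate. I therefore take the product ratio s, the left-handed product over the right-handed product summed over the readings at 8.00 h of the winter, dusk and dawn runs; as a reading it is 6.57, and it carries their scatter. If the two substrates stay level, every portion of product comes in this ratio, the selectivity factor. The excess is then s less one over s plus one, 73.6 %, at 12 min and at 10 h alike, and left-handed product is 86.8 % of whatever has reacted.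

The forecast gives 74 %, 73 % and 65 % reacted, holding that “the excess should barely move with time or conversion”.

The flask gives 73.8 %, 73.8 % and 66.5 %.

    partner + free catalyst + left-handed substrate → free catalyst + left-handed product (k = 100 L² mol⁻² min⁻¹)
    partner + free catalyst + right-handed substrate → free catalyst + right-handed product (k = 15.0 L² mol⁻² min⁻¹)
    left-handed substrate ⇌ right-handed substrate (k = 0.350 min⁻¹)
    free catalyst + impurity → spent catalyst (k = 4400 L mol⁻¹ min⁻¹)
    2 partner → homo dimer (k = 0.0280 L mol⁻¹ min⁻¹)
    partner + precatalyst → free catalyst + spent reagent (k = 0.280 L mol⁻¹ min⁻¹)

In this flask at 0.702 h, left-handed substrate has a half-life of 2.0 min by the forward step to right-handed substrate alone, far shorter than the 1.3 h by its reaction to left-handed product. At 10 h the excess of right-handed substrate among what is left of the two is 0.0606 %. The share from s, applied to the flask's conversion, gives 57.7 % of the charge as left-handed product, and the flask holds 57.8 %. A neighbour flask with 0.0025 M of precatalyst reaches 91.9 % reacted, for which the same share gives 79.8 %, and it holds 79.7 %.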